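## Structural features

The target is a eudesmane: two six-membered carbocycles, ring A (C1–C5, C10) and ring B (C5–C10), trans-fused through the C5–C10 bond, with an angular methyl (C14) on quaternary C10 and a 5α hydrogen. Ring A carries four contiguous stereocentres, C3–C4–C5–C10: an axial 3α-acyloxy group, a tertiary carbinol at C4 (equatorial 4α-OH, axial 4β-methyl C15), the ring-fusion hydrogen and the quaternary centre; the two oxygens at C3 and C4 are cis. Ring B holds a C8 ketone conjugated with an exocyclic, tetrasubstituted C7=C11 isopropylidene (C12, C13), and C9 is a methylene locked between the ketone and C10. The acyl residue is (S)-3-methylpentanoate, whose remote stereocentre is best imported intact. Fragile elements are the enone (dissolving metals, hydrides, peracids, deconjugation), the secondary ester next to a free tertiary alcohol (hydrolysis, acyl shift) and the tertiary alcohol itself (dehydration, ketol rearrangement while C3 is a ketone). The real difficulty is to fix the absolute configuration of quaternary C10 and relay it to C5, C4 and C3 while a reducible and oxidisable ring B is carried along. The key step reads the C8 carbonyl and the C7 isopropylidene of ring B as an oxidised and isomerised homoallylic alcohol, that is, as the product of a carbonyl-ene reaction between a C8 aldehyde (attached to C10 through C9) and a prenyl group (C6, C7, C11–C13) on C5 of a preformed ring A.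

## Logic of the disconnections

25 to 24: no skeletal bond is cut; the C7=C11 double bond is moved back to C11=C12. The conjugated enone is incompatible with dissolving metal, hydride and peracid, so it is created last. The forward step needs a base strong enough for the prototropic shift and mild enough to spare the ester.

24 to 23 to 22: the C8 carbonyl is taken back to a C8–O–H and then to a C8–O–Si bond. This leaves ring B as a protected homoallylic alcohol, inert during all ring A chemistry. The forward steps need a desilylation that leaves the ester alone and a neutral oxidant.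

22 to 19 and 20 (through 21): the ester C(acyl)–O3 bond is cut. The chiral acyl unit is purchased as 20 and attached once, late. The forward step must distinguish the secondary C3 hydroxyl from the tertiary C4 hydroxyl.

19 to 18: the C3–H bond is cut (hydride). The C3 stereocentre becomes a ketone that also explains the C4 oxygen. The forward step needs hydride delivery on the β face to give the axial alcohol.

18 to 16 (through 17) and 16 to 14 (through 15): the C4–O bond and the C5–H bond are cut. One enone then accounts for C3, C4 and C5. The forward steps need α-face protonation at C5, α-face oxygenation at C4, and a peracid that prefers the enol ether over the isopropenyl group.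

14 to 13: the O8–Si bond is cut; this is only protection.

13 to 12: the C7–C8 bond is cut and ring B is opened. A bicycle with three stereocentres becomes a monocycle with one, the quaternary carbon. The forward step needs activation of the aldehyde beside an enone, bonding at C7 and not at C11, and clean hydrogen transfer from a methyl group. In 12 the quaternary carbon is drawn with its R configuration, and the aldehyde is set free from an acetal only in the operation that makes 12.

12 to 8 and 9 (through 10 and 11): the C5–C6 bond between ring and prenyl group is cut and the enone is transposed back to a vinylogous ester. The side chain comes from purchased 9. The forward step needs attack through the unsubstituted terminus of the allylic metal on a hindered carbonyl.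

8 to 7 to 6: the acetal C–O bonds are cut, then the aldehyde carbon is traced to a terminal olefin (one carbon lost on cleavage). This leads back to a plain allyl group on the quaternary carbon. The forward steps need olefin cleavage that ignores the enol ether and an acetal that survives an organometallic.

6 to 5: the bond between the quaternary carbon and the allyl CH2 is cut. This is the only step that creates absolute configuration from achiral or racemic material. It needs a catalyst that controls the enolate face.

5 to 4 to 2 and 3, and 2 to 1: the ring–CH3 bond, the ring–CO2allyl bond and the enol ether O–C bond are cut. This leads back to the symmetrical dione 1 and the chloroformate 3. The forward steps need C-acylation rather than O-acylation at the kinetic enolate.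

## Other disconnections considered

Alternative 1: Cutting C4–C5 and C9–C10 opens both rings and leads to the acyclic enyne keto ester A1, methyl (6E)-7-methyl-3-oxododec-6-en-10-ynoate.
- Forward key step: the cationic monovalent gold complex made from MeO-DTBM-BIPHEP(AuCl)2 of the appropriate handedness and AgSbF6 would activate the C3≡C4 alkyne. C5 of the E olefin would attack C4, and the enol carbon C9 of the keto ester would trap the tertiary C10 cation, giving the bicyclic enol ester A2 with the trans ring fusion.
- In favour: both rings and both ring-fusion stereocentres come from an achiral chain in one catalytic step. The C3=C4 olefin left in A2 is ideally placed for α-face syn-dihydroxylation to the cis 3α,4α-diol, so no ketone reduction and no dissolving-metal step are needed. The keto ester allows regiocontrolled functionalisation at C7.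
- Against: the alkyne must carry the C15 methyl and the terminator is a carbon nucleophile. Enantioselective gold-initiated bicyclisations are best established for terminal alkynes and heteroatom or arene terminators, so both regiochemistry (six-membered versus five-membered first ring) and enantiocontrol would have to be established. C11–C13 are still missing and the ester carbon must be removed.
- Comparison: on step economy and on the C3/C4 oxygenation this route is the better one. On mechanism it is a cationic cascade under catalyst control, against a pericyclic closure on a substrate whose stereocentre is already fixed. On reliability of absolute control the chosen plan is stronger, because every step in it has close precedent on the same substrate class.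

Alternative 2: Cutting C5–C6 and C9–C10 takes ring B apart into the diene A3, 2-(tert-butyldimethylsilyloxy)-3-(phenylthio)buta-1,3-diene, and the enal A4, (2E,4S)-4-(tert-butyldimethylsilyloxy)-2-methylpent-2-enal.
- Forward key step: a chiral oxazaborolidinium triflimide would activate A4 and the Diels–Alder addition would give the cyclohexene aldehyde A5. Sulfur fixes the orientation (C7 para to C10) and the E geometry translates into the trans relation of formyl group and side chain.
- In favour: the route is convergent. Quaternary C10 and C5 are set together. C8 appears as a regiodefined enol ether, the sulfur at C7 is a handle for the isopropylidene, and A4 comes from the lactate pool.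
- Against: a trisubstituted, β-branched enal is a sluggish dienophile and the acid-labile silyloxy diene must survive a strong Lewis acid. Catalyst and the resident stereocentre of A4 must be matched. Ring A is absent from A5: C2 and C3 must be added and the C3–C4 bond closed, and the secondary carbinol carbon C4 must be oxidised and rebuilt as a tertiary one.
- Comparison: it equals the chosen plan in setting the quaternary centre catalytically and is better in convergence. It is weaker in structure and step economy, because the chosen plan has ring A complete before the key step and needs only functional-group changes afterwards.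

Alternative 3: Cutting C1–C10 leads to the vinyl ketone A6, 4-[(8S)-7-methylidene-1,4-dioxaspiro[4.5]decan-8-yl]pent-1-en-3-one.
- Forward key step: Fe(acac)3 and PhSiH3 would transfer a hydrogen atom to the C14 methylene. The tertiary C10 radical would add to C1 of the enone and close ring A, giving the ketal ketone A7.
- In favour: the quaternary carbon is made under mild, neutral conditions from a simple olefin. A7 already has the C3 ketone, the C4 methyl and the C5 hydrogen, so no dissolving-metal reduction is needed and α-hydroxylation can follow directly; on this point it is the equal or the better of the chosen plan.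
- Against: the configuration of C10 rests on substrate control only (cis against trans fusion in the radical closure). C5 must be made enantiomerically enriched beforehand. Simple reduction of the radical or of the enone competes. C11–C13 must be attached late at C7 by an aldol-type condensation, which constrains the order of the ester-forming steps.
- Comparison: step count is similar. Functional-group tolerance of the key step is better. Stereocontrol at C10 is weaker than with the ligand-controlled allylation of the chosen plan.

Key step: step 8

Assumption 1: bicyclic compounds are named on the eudesmane skeleton (C14 = methyl on C10, C15 = methyl on C4, C11–C13 = the three-carbon unit on C7; α is the face opposite to C14); the target is (3R,4S,5R,10R) with an (S) acyl group.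

Assumption 2: the PHOX ligand is taken to induce the same sense in the vinylogous ester as in simple 2-methylcyclohexanone enolates, so the (R) ligand is chosen to give (R)-6; if the sense were opposite, the (S) ligand would be used.

## Route

Step 1
Reactants: 1 2-methylcyclohexane-1,3-dione
Product: 2 2-methyl-3-(2-methylpropoxy)cyclohex-2-en-1-one
Conditions: i-BuOH, p-TsOH·H2O (cat.), PhMe, reflux, Dean–Stark
Reagents that add atoms: 2-methylpropan-1-ol, CC(C)CO
Why: Acid-catalysed enol etherification of a cyclic 1,3-dione, driven by azeotropic removal of water; the dione is symmetrical, so one vinylogous ester results and no stereocentre is formed.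

Step 2
Reactants: 2 2-methyl-3-(2-methylpropoxy)cyclohex-2-en-1-one; 3 allyl chloroformate
Product: 4 prop-2-en-1-yl 3-methyl-4-(2-methylpropoxy)-2-oxocyclohex-3-ene-1-carboxylate (racemic)
Conditions: LiN(i-Pr)2 (2.1 equiv), THF, −78 °C; 3, −78 → 0 °C; aq NH4Cl
Reagents that add atoms: none
Why: Kinetic deprotonation at the α′ carbon gives the cross-conjugated lithium dienolate, which undergoes Claisen-type C-acylation in THF without polar additives; the second equivalent of base stores the more acidic keto ester as its enolate; the new stereocentre is racemic and is erased in step 4.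

Step 3
Reactants: 4 prop-2-en-1-yl 3-methyl-4-(2-methylpropoxy)-2-oxocyclohex-3-ene-1-carboxylate
Product: 5 prop-2-en-1-yl 1,3-dimethyl-4-(2-methylpropoxy)-2-oxocyclohex-3-ene-1-carboxylate (racemic)
Conditions: MeI, K2CO3, acetone, 50 °C
Reagents that add atoms: iodomethane, CI
Why: C-Methylation of the stabilised keto ester enolate builds the quaternary carbon as a racemate, which is acceptable because the next step is stereoablative.

Step 4
Reactants: 5 prop-2-en-1-yl 1,3-dimethyl-4-(2-methylpropoxy)-2-oxocyclohex-3-ene-1-carboxylate
Product: 6 (6R)-2,6-dimethyl-3-(2-methylpropoxy)-6-(prop-2-en-1-yl)cyclohex-2-en-1-one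
Conditions: Pd2(dba)3 (zerovalent palladium source, 2.5 mol %), (R)-t-Bu-PHOX (6 mol %), PhMe, 30 °C
Reagents that add atoms: none
Why: Decarboxylative asymmetric Tsuji–Trost allylation: zerovalent palladium ionises the allyl ester, loss of CO2 gives an achiral enolate on the allylpalladium–PHOX cation, and ligand-controlled C–C bond formation sets the quaternary stereocentre (future C10) as R whatever the configuration of 5.

Step 5
Reactants: 6 (6R)-2,6-dimethyl-3-(2-methylpropoxy)-6-(prop-2-en-1-yl)cyclohex-2-en-1-one
Product: 7 2-[(1R)-1,3-dimethyl-4-(2-methylpropoxy)-2-oxocyclohex-3-en-1-yl]acetaldehyde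
Conditions: OsO4 (2 mol %), NaIO4 (4 equiv), 2,6-lutidine, dioxane–H2O, rt
Reagents that add atoms: osmium tetroxide (catalytic oxygen carrier), O=[Os](=O)(=O)=O; sodium periodate (terminal oxidant), [Na+].[O-]I(=O)(=O)=O
Why: Lemieux–Johnson cleavage: the monosubstituted olefin is dihydroxylated and the diol is cleaved by periodate, whereas the tetrasubstituted push–pull enol ether double bond is too electron-poor and hindered to compete; the quaternary centre is untouched.

Step 6
Reactants: 7 2-[(1R)-1,3-dimethyl-4-(2-methylpropoxy)-2-oxocyclohex-3-en-1-yl]acetaldehyde
Product: 8 (6R)-6-(2,2-dimethoxyethyl)-2,6-dimethyl-3-(2-methylpropoxy)cyclohex-2-en-1-one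
Conditions: HC(OMe)3, MeOH, PPTS (cat.), rt
Reagents that add atoms: trimethyl orthoformate, COC(OC)OC; methanol, CO
Why: Acid-catalysed acetalisation of the unhindered aldehyde with orthoformate as dehydrating agent; the conjugated, hindered ring carbonyl does not ketalise, and any alkoxy exchange at the enol ether is harmless because that group is expelled in step 7.

Step 7
Reactants: 8 (6R)-6-(2,2-dimethoxyethyl)-2,6-dimethyl-3-(2-methylpropoxy)cyclohex-2-en-1-one; 9 1-chloro-3-methylbut-2-ene
Product: 12 2-[(1R)-1,3-dimethyl-2-(3-methylbut-2-en-1-yl)-4-oxocyclohex-2-en-1-yl]acetaldehyde, via prenylbarium chloride 10 (not isolated), via tertiary carbinol adduct 11 (not isolated)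
Conditions: BaI2, LiC12H10 (lithium biphenylide, 2 equiv), THF, rt; 9, −78 °C; 8, −78 °C; then 1 M HCl, THF–H2O, 0 °C → rt
Reagents that add atoms: water, O
Why: Allylic barium reagents add to ketones through their unsubstituted terminus, so the prenyl unit arrives linear on the ring carbonyl carbon (the carbinol centre is destroyed at once); aqueous acid then effects the Stork–Danheiser transposition (ionisation of the alkoxy-stabilised tertiary allylic alcohol, hydration, loss of isobutanol) and hydrolyses the dimethyl acetal in the same operation; the quaternary stereocentre cannot epimerise.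

Step 8
Reactants: 12 2-[(1R)-1,3-dimethyl-2-(3-methylbut-2-en-1-yl)-4-oxocyclohex-2-en-1-yl]acetaldehyde
Product: 13 8α-hydroxyeudesma-4,11-dien-3-one (7β-isopropenyl; 10β-methyl; 7R,8S,10R)
Conditions: Me2AlCl (2.2 equiv), CH2Cl2, −78 → −20 °C; then 1 M HCl, 0 °C
Reagents that add atoms: none
Why: Me2AlCl binds the aldehyde oxygen, C7 of the trisubstituted olefin attacks C8 while a hydrogen of a C11 methyl passes to oxygen through a six-membered array (concerted but asynchronous, with positive charge building at tertiary C11), and the alcohol–aluminium complex loses methane to a stable alkoxide, which removes the proton that could start cationic side reactions. The closest known reaction type is the Lewis-acid-promoted intramolecular carbonyl-ene cyclisation of unsaturated aldehydes bearing a trisubstituted olefin, as in citronellal to isopulegol. Ring B closes as a six-membered ring in which both the C8=O and the C7=C11 π bonds stay exocyclic, through a chair-like transition state. At C8 the aluminium-bound oxygen takes the equatorial position to avoid a 1,3-diaxial contact with the axial C10 methyl, giving 8α-OH. At C7 the olefin unit lies equatorial, giving the 7β-isopropenyl group trans to the hydroxyl; both centres are erased later, so a mixture would be tolerated. Chemoselectivity is needed for the aldehyde over the enone: both carbonyls bind aluminium (hence more than two equivalents), but only the aldehyde has the olefin within reach. Regioselectivity is needed for C7 over C11: bonding at C7 gives a six-membered ring and a tertiary cationic centre, bonding at C11 would need a seven-membered ring and a secondary one. The quaternary C10 centre is configurationally fixed throughout.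

Step 9
Reactants: 13 8α-hydroxyeudesma-4,11-dien-3-one
Product: 14 8α-(tert-butyldimethylsilyloxy)eudesma-4,11-dien-3-one
Conditions: TBSCl, imidazole, DMF, rt
Reagents that add atoms: tert-butyldimethylsilyl chloride, CC(C)(C)[Si](C)(C)Cl
Why: Standard silylation of an equatorial secondary alcohol; the silyl ether shields O8 from dissolving metal, hydride and acylation and withstands the mild acid used later.

Step 10
Reactants: 14 8α-(tert-butyldimethylsilyloxy)eudesma-4,11-dien-3-one
Product: 16 8α-(tert-butyldimethylsilyloxy)-3-(trimethylsilyloxy)-5α-eudesma-3,11-diene, via lithium enolate 15 (not isolated)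
Conditions: Li, NH3(l), THF, t-BuOH (1 equiv), −78 °C; isoprene; −NH3; Me3SiCl, Et3N, THF, −78 → 0 °C
Reagents that add atoms: chlorotrimethylsilane, C[Si](C)(C)Cl
Why: Dissolving-metal (Birch-type) reduction of the enone: the β-carbanion is protonated at C5 on the α face, anti to the axial C10 methyl, which gives the trans ring fusion; the regiodefined C3–C4 lithium enolate is then O-silylated; the isolated olefin and the silyl ether are inert.

Step 11
Reactants: 16 8α-(tert-butyldimethylsilyloxy)-3-(trimethylsilyloxy)-5α-eudesma-3,11-diene
Product: 18 8α-(tert-butyldimethylsilyloxy)-4α-hydroxy-5α-eudesm-11-en-3-one (4β-methyl), via silyloxy ketone 17 (not isolated)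
Conditions: mCPBA (1.05 equiv), NaHCO3, CH2Cl2, −20 °C; then citric acid, MeOH, rt
Reagents that add atoms: 3-chloroperoxybenzoic acid, OOC(=O)c1cccc(Cl)c1
Why: Rubottom oxidation: the peracid epoxidises the electron-rich tetrasubstituted silyl enol ether, far faster than the 1,1-disubstituted olefin, from the α face opposite the axial C10 methyl; ring opening with 1,4-silyl shift gives the silyloxy ketone, and mild acidic methanolysis frees the tertiary alcohol without touching the TBS ether.

Step 12
Reactants: 18 8α-(tert-butyldimethylsilyloxy)-4α-hydroxy-5α-eudesm-11-en-3-one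
Product: 19 8α-(tert-butyldimethylsilyloxy)-5α-eudesm-11-ene-3α,4α-diol
Conditions: LiBH(sec-Bu)3 (2.5 equiv), THF, −78 °C; then H2O
Reagents that add atoms: none
Why: The bulky trialkylborohydride avoids the axial trajectory on the α face (1,3-diaxial hydrogens at C1 and C5) and attacks equatorially from the β side, giving the axial 3α-alcohol cis to the 4α-hydroxyl, as is typical for 3-ketones next to a fully substituted C4 in trans-decalins.

Step 13
Reactants: 19 8α-(tert-butyldimethylsilyloxy)-5α-eudesm-11-ene-3α,4α-diol; 20 (S)-3-methylpentanoic acid
Product: 22 8α-(tert-butyldimethylsilyloxy)-4α-hydroxy-5α-eudesm-11-en-3α-yl (3S)-3-methylpentanoate, via (S)-3-methylpentanoyl chloride 21 (not isolated)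
Conditions: 20, (COCl)2, DMF (cat.), CH2Cl2, 0 °C → rt; then 19, pyridine, DMAP (cat.), CH2Cl2, 0 °C → rt
Reagents that add atoms: none
Why: Acylation of the secondary alcohol by the acid chloride under nucleophilic catalysis; the tertiary C4 hydroxyl is too hindered to react, and the β-stereocentre of the acyl unit cannot be lost by enolisation or ketene formation.

Step 14
Reactants: 22 8α-(tert-butyldimethylsilyloxy)-4α-hydroxy-5α-eudesm-11-en-3α-yl (3S)-3-methylpentanoate
Product: 23 4α,8α-dihydroxy-5α-eudesm-11-en-3α-yl (3S)-3-methylpentanoate
Conditions: HF·pyridine, pyridine, THF, 0 °C → rt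
Reagents that add atoms: none
Why: Buffered fluoride cleaves the Si–O bond (driven by the Si–F bond) without hydrolysing or shifting the ester and without dehydrating the tertiary alcohol.

Step 15
Reactants: 23 4α,8α-dihydroxy-5α-eudesm-11-en-3α-yl (3S)-3-methylpentanoate
Product: 24 4α-hydroxy-8-oxo-5α-eudesm-11-en-3α-yl (3S)-3-methylpentanoate
Conditions: Dess–Martin periodinane, NaHCO3, CH2Cl2, 0 °C → rt
Reagents that add atoms: none
Why: Dess–Martin oxidation of the secondary alcohol under buffered, near-neutral conditions; tertiary alcohol, ester and olefin are inert and the C8 stereocentre is removed.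

Step 16
Reactants: 24 4α-hydroxy-8-oxo-5α-eudesm-11-en-3α-yl (3S)-3-methylpentanoate
Product: 25 4α-hydroxy-8-oxo-5α-eudesm-7(11)-en-3α-yl (3S)-3-methylpentanoate (target; 3R,4S,5R,10R)
Conditions: DBU (0.5 equiv), PhMe, rt → 40 °C
Reagents that add atoms: none
Why: Base-mediated prototropic shift (deprotonation at C7, protonation at C12) moves the β,γ double bond into conjugation, as in the isopulegone-to-pulegone isomerisation; the tetrasubstituted conjugated enone is the thermodynamic product, the C7 stereocentre vanishes, and the non-nucleophilic amidine spares the ester.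

## Compound list

1 | 2-methylcyclohexane-1,3-dione | CC1C(=O)CCCC1=O | starting material
2 | 2-methyl-3-(2-methylpropoxy)cyclohex-2-en-1-one | CC(C)COC1=C(C)C(=O)CCC1 | intermediate
3 | allyl chloroformate | C=CCOC(Cl)=O | starting material
4 | prop-2-en-1-yl 3-methyl-4-(2-methylpropoxy)-2-oxocyclohex-3-ene-1-carboxylate (racemic) | CC(C)COC1=C(C)C(=O)C(C(=O)OCC=C)CC1 | intermediate
5 | prop-2-en-1-yl 1,3-dimethyl-4-(2-methylpropoxy)-2-oxocyclohex-3-ene-1-carboxylate (racemic) | CC(C)COC1=C(C)C(=O)C(C)(C(=O)OCC=C)CC1 | intermediate
6 | (6R)-2,6-dimethyl-3-(2-methylpropoxy)-6-(prop-2-en-1-yl)cyclohex-2-en-1-one | CC(C)COC1=C(C)C(=O)[C@@](C)(CC=C)CC1 | intermediate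
7 | 2-[(1R)-1,3-dimethyl-4-(2-methylpropoxy)-2-oxocyclohex-3-en-1-yl]acetaldehyde | CC(C)COC1=C(C)C(=O)[C@@](C)(CC=O)CC1 | intermediate
8 | (6R)-6-(2,2-dimethoxyethyl)-2,6-dimethyl-3-(2-methylpropoxy)cyclohex-2-en-1-one | CC(C)COC1=C(C)C(=O)[C@@](C)(CC(OC)OC)CC1 | intermediate
9 | 1-chloro-3-methylbut-2-ene | CC(C)=CCCl | starting material
10 | (3-methylbut-2-en-1-yl)barium chloride | CC(C)=CC[Ba]Cl | intermediate (not isolated)
11 | (6R)-6-(2,2-dimethoxyethyl)-2,6-dimethyl-1-(3-methylbut-2-en-1-yl)-3-(2-methylpropoxy)cyclohex-2-en-1-ol (epimers at C1; formed as its barium alkoxide) | CC(C)COC1=C(C)C(O)(CC=C(C)C)[C@@](C)(CC(OC)OC)CC1 | intermediate (not isolated)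
12 | 2-[(1R)-1,3-dimethyl-2-(3-methylbut-2-en-1-yl)-4-oxocyclohex-2-en-1-yl]acetaldehyde | CC1=C(CC=C(C)C)[C@@](C)(CC=O)CCC1=O | intermediate (precursor of the key step)
13 | 8α-hydroxyeudesma-4,11-dien-3-one (7R,8S,10R) | CC1=C2C[C@H](C(C)=C)[C@@H](O)C[C@@]2(C)CCC1=O | intermediate (product of the key step)
14 | 8α-(tert-butyldimethylsilyloxy)eudesma-4,11-dien-3-one | CC1=C2C[C@H](C(C)=C)[C@@H](O[Si](C)(C)C(C)(C)C)C[C@@]2(C)CCC1=O | intermediate
15 | lithium 8α-(tert-butyldimethylsilyloxy)-5α-eudesma-3,11-dien-3-olate | CC1=C(O[Li])CC[C@]2(C)C[C@H](O[Si](C)(C)C(C)(C)C)[C@@H](C(C)=C)C[C@@H]12 | intermediate (not isolated)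
16 | 8α-(tert-butyldimethylsilyloxy)-3-(trimethylsilyloxy)-5α-eudesma-3,11-diene | CC1=C(O[Si](C)(C)C)CC[C@]2(C)C[C@H](O[Si](C)(C)C(C)(C)C)[C@@H](C(C)=C)C[C@@H]12 | intermediate
17 | 8α-(tert-butyldimethylsilyloxy)-4α-(trimethylsilyloxy)-5α-eudesm-11-en-3-one | O=C1CC[C@]2(C)C[C@H](O[Si](C)(C)C(C)(C)C)[C@@H](C(C)=C)C[C@H]2[C@]1(C)O[Si](C)(C)C | intermediate (not isolated)
18 | 8α-(tert-butyldimethylsilyloxy)-4α-hydroxy-5α-eudesm-11-en-3-one | O=C1CC[C@]2(C)C[C@H](O[Si](C)(C)C(C)(C)C)[C@@H](C(C)=C)C[C@H]2[C@]1(C)O | intermediate
19 | 8α-(tert-butyldimethylsilyloxy)-5α-eudesm-11-ene-3α,4α-diol | O[C@@H]1CC[C@]2(C)C[C@H](O[Si](C)(C)C(C)(C)C)[C@@H](C(C)=C)C[C@H]2[C@]1(C)O | intermediate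
20 | (S)-3-methylpentanoic acid | CC[C@H](C)CC(=O)O | starting material
21 | (S)-3-methylpentanoyl chloride | CC[C@H](C)CC(Cl)=O | intermediate (not isolated)
22 | 8α-(tert-butyldimethylsilyloxy)-4α-hydroxy-5α-eudesm-11-en-3α-yl (3S)-3-methylpentanoate | CC[C@H](C)CC(=O)O[C@@H]1CC[C@]2(C)C[C@H](O[Si](C)(C)C(C)(C)C)[C@@H](C(C)=C)C[C@H]2[C@]1(C)O | intermediate
23 | 4α,8α-dihydroxy-5α-eudesm-11-en-3α-yl (3S)-3-methylpentanoate | CC[C@H](C)CC(=O)O[C@@H]1CC[C@]2(C)C[C@H](O)[C@@H](C(C)=C)C[C@H]2[C@]1(C)O | intermediate
24 | 4α-hydroxy-8-oxo-5α-eudesm-11-en-3α-yl (3S)-3-methylpentanoate | CC[C@H](C)CC(=O)O[C@@H]1CC[C@]2(C)CC(=O)[C@@H](C(C)=C)C[C@H]2[C@]1(C)O | intermediate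
25 | 4α-hydroxy-8-oxo-5α-eudesm-7(11)-en-3α-yl (3S)-3-methylpentanoate | CC[C@H](C)CC(=O)O[C@@H]1CC[C@]2(C)CC(=O)C(=C(C)C)C[C@H]2[C@]1(C)O | target

## Step count and least certain steps

Total step count: 16. Longest linear sequence: 16 steps, from 1 to 25; 3, 9 and 20 enter as purchased materials.

Step 8 (key step). What may go wrong: capture of the developing C11 cation by chloride, or loss of a proton other than the methyl hydrogen, leading to Prins-type products or olefin isomers; sequestration of the Lewis acid by the more basic enone oxygen, leading to slow closure; methyl transfer from aluminium to the aldehyde. Fallback: the ring would be closed as a stepwise Prins cyclisation ending in hydration. It sets out from 12: dilute aqueous H2SO4 in THF should give 8,11-dihydroxyeudesm-4-en-3-one F1 (C7/C8 stereoisomers, both acceptable). TBSCl and imidazole would silylate only the secondary hydroxyl, giving 8-(tert-butyldimethylsilyloxy)-11-hydroxyeudesm-4-en-3-one F2. Syn-dehydration of the tertiary alcohol with Burgess reagent (PhMe, 50 °C) should favour removal of a methyl hydrogen and give the isopropenyl compound, rejoining the route at 14. Any C7/C8 stereoisomers of 14 would be carried along and converge at 25, where both centres are gone.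

Step 7. What may go wrong: incomplete addition to the hindered ring carbonyl, attack through the substituted terminus of the allylic metal, or premature acid-induced closure of the freed aldehyde onto the prenyl olefin during hydrolysis. Fallback: the prenyl group would be built in two stages. It sets out from 8: CH2=CHCH2MgBr (THF, −78 → 0 °C), a small nucleophile without regiochemical ambiguity, followed by the same acid treatment should give 2-[(1R)-1,3-dimethyl-4-oxo-2-(prop-2-en-1-yl)cyclohex-2-en-1-yl]acetaldehyde F3. Olefin cross-metathesis with 2-methylbut-2-ene (second-generation Grubbs catalyst, CH2Cl2, 40 °C) would then convert the allyl into the prenyl group, returning at 12.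

Step 11. What may go wrong: competing epoxidation of the isopropenyl group, or hydrolysis of the silyl enol ether before it is oxidised. Fallback: the oxygen would be delivered to the enolate and not to the enol ether. It sets out from 16: MeLi (THF, 0 °C) regenerates the lithium enolate 15, and 2-(phenylsulfonyl)-3-phenyloxaziridine at −78 °C, which does not attack isolated olefins, should hydroxylate C4 from the α face, returning at 18.

Step 12. What may go wrong: poor facial selectivity, with hydride delivery on the α face giving the trans diol, possibly assisted by coordination to the neighbouring hydroxyl. Fallback: both oxygens would be set in one syn-dihydroxylation. It sets out from 14 and returns at 25.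
- Li/NH3 reduction of 14 as in step 10, with the enolate trapped by PhNTf2, should give 8α-(tert-butyldimethylsilyloxy)-5α-eudesma-3,11-dien-3-yl trifluoromethanesulfonate F4.
- Pd(OAc)2, PPh3, Bu3N and HCO2H (DMF, 60 °C) would reduce the triflate to 8α-(tert-butyldimethylsilyloxy)-5α-eudesma-3,11-diene F5.
- HF·pyridine would give 5α-eudesma-3,11-dien-8α-ol F6.
- Dess–Martin oxidation would give 5α-eudesma-3,11-dien-8-one F7.
- DBU would give 5α-eudesma-3,7(11)-dien-8-one F8.
- OsO4 (cat.) with N-methylmorpholine N-oxide should dihydroxylate only the electron-rich C3=C4 olefin, from the α face, giving 3α,4α-dihydroxy-5α-eudesm-7(11)-en-8-one F9.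
- Acylation of the secondary hydroxyl with 21 (from 20) as in step 13 would give 25.

Step 2. What may go wrong: O-acylation of the dienolate in place of C-acylation. Fallback: the order of the two bond formations would be reversed, so that either mode of acylation is productive. It sets out from 2: LiN(i-Pr)2 then MeI should give 2,6-dimethyl-3-(2-methylpropoxy)cyclohex-2-en-1-one F10. LiN(i-Pr)2 with 3 would then O-acylate the hindered tetrasubstituted enolate to 2,6-dimethyl-5-(2-methylpropoxy)cyclohexa-1,5-dien-1-yl prop-2-en-1-yl carbonate F11. Under the conditions of step 4 this enol carbonate should lose CO2 to the same palladium enolate, returning at 6; any C-acylated material formed alongside is 5 and converges as well.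

## Further compounds

F1 | step 8 | 8,11-dihydroxyeudesm-4-en-3-one (10β-methyl; C7/C8 stereoisomers) | CC1=C2CC(C(C)(C)O)C(O)C[C@@]2(C)CCC1=O
F2 | step 8 | 8-(tert-butyldimethylsilyloxy)-11-hydroxyeudesm-4-en-3-one (10β-methyl; C7/C8 stereoisomers) | CC1=C2CC(C(C)(C)O)C(O[Si](C)(C)C(C)(C)C)C[C@@]2(C)CCC1=O
F3 | step 7 | 2-[(1R)-1,3-dimethyl-4-oxo-2-(prop-2-en-1-yl)cyclohex-2-en-1-yl]acetaldehyde | CC1=C(CC=C)[C@@](C)(CC=O)CCC1=O
F0 | step 11 | none | none
F4 | step 12 | 8α-(tert-butyldimethylsilyloxy)-5α-eudesma-3,11-dien-3-yl trifluoromethanesulfonate | CC1=C(OS(=O)(=O)C(F)(F)F)CC[C@]2(C)C[C@H](O[Si](C)(C)C(C)(C)C)[C@@H](C(C)=C)C[C@@H]12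
F5 | step 12 | 8α-(tert-butyldimethylsilyloxy)-5α-eudesma-3,11-diene | CC1=CCC[C@]2(C)C[C@H](O[Si](C)(C)C(C)(C)C)[C@@H](C(C)=C)C[C@@H]12
F6 | step 12 | 5α-eudesma-3,11-dien-8α-ol | CC1=CCC[C@]2(C)C[C@H](O)[C@@H](C(C)=C)C[C@@H]12
F7 | step 12 | 5α-eudesma-3,11-dien-8-one | CC1=CCC[C@]2(C)CC(=O)[C@@H](C(C)=C)C[C@@H]12
F8 | step 12 | 5α-eudesma-3,7(11)-dien-8-one | CC1=CCC[C@]2(C)CC(=O)C(=C(C)C)C[C@@H]12
F9 | step 12 | 3α,4α-dihydroxy-5α-eudesm-7(11)-en-8-one | O[C@@H]1CC[C@]2(C)CC(=O)C(=C(C)C)C[C@H]2[C@]1(C)O
F10 | step 2 | 2,6-dimethyl-3-(2-methylpropoxy)cyclohex-2-en-1-one (racemic) | CC(C)COC1=C(C)C(=O)C(C)CC1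
F11 | step 2 | 2,6-dimethyl-5-(2-methylpropoxy)cyclohexa-1,5-dien-1-yl prop-2-en-1-yl carbonate | CC(C)COC1=C(C)C(OC(=O)OCC=C)=C(C)CC1
A1 | alternative 1 | methyl (6E)-7-methyl-3-oxododec-6-en-10-ynoate | CC#CCC/C(C)=C/CCC(=O)CC(=O)OC
A2 | alternative 1 | methyl 8-hydroxy-11,12,13-trinor-5α-eudesma-3,8-diene-9-carboxylate (10β-methyl) | CC1=CCC[C@]2(C)C(C(=O)OC)=C(O)CC[C@@H]12
A3 | alternative 2 | 2-(tert-butyldimethylsilyloxy)-3-(phenylthio)buta-1,3-diene | C=C(O[Si](C)(C)C(C)(C)C)C(=C)Sc1ccccc1
A4 | alternative 2 | (2E,4S)-4-(tert-butyldimethylsilyloxy)-2-methylpent-2-enal | O=C/C(C)=C/[C@H](C)O[Si](C)(C)C(C)(C)C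
A5 | alternative 2 | 3-(tert-butyldimethylsilyloxy)-6-[(S)-1-(tert-butyldimethylsilyloxy)ethyl]-1-methyl-4-(phenylthio)cyclohex-3-ene-1-carbaldehyde (formyl trans to the side chain) | O=C[C@]1(C)CC(O[Si](C)(C)C(C)(C)C)=C(Sc2ccccc2)C[C@H]1[C@H](C)O[Si](C)(C)C(C)(C)C
A6 | alternative 3 | 4-[(8S)-7-methylidene-1,4-dioxaspiro[4.5]decan-8-yl]pent-1-en-3-one (epimers at C4 of the pentenone) | C=CC(=O)C(C)[C@@H]1CCC2(OCCO2)CC1=C
A7 | alternative 3 | (5α,10β)-8,8-ethylenedioxy-11,12,13-trinoreudesman-3-one (C4 epimers) | CC1C(=O)CC[C@]2(C)CC3(OCCO3)CC[C@@H]12
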